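Numbering (clerodane type): C5 is the quaternary carbon carrying the lactone CH2 (C19); C4/C18 are the lactone α‑carbon and carbonyl; C10 is the ring‑fusion CH; C1 carries the furan; C2 is the carbinol; C7 the acetoxy carbon; C8/C9 carry methyls C17/C20; C11–C12 is the CH2–C=O bridge. Ring A = C5–C10, ring B = C1–C5 plus C10, ring C = the cycloheptanone.
Enabling feature: ring B is a 2‑oxygenated cyclohexene fused through C4–C5 to the butenolide and through C5–C10 to ring A. It is therefore the [4+2] adduct of an oxy‑diene C10=C1–C2(O)=C3 and the butenolide alkene C4=C5, joined by C6–C9, and the retrosynthesis cuts C5–C10 and C3–C4 together.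
Further cuts: C12–furan C3 (Friedel–Crafts), C1–furan C2 (enolate arylation), C9–C11 (Mukaiyama–Michael), C9–C10 (Stille), C1–C2 (acyl‑destannylation), C4=C5 (metathesis) and C6–C7 (allylation). This gives seven bought pieces; the dichloride supplies C5, C6 and C19 (its fourth carbon leaves as ethene) and acrylate supplies C4 and C18.
Forward ring order: butenolide by metathesis, then rings A and B in one intramolecular Diels–Alder step, then ring C by acylation of the furan, then release of C3=C4 from the C3 sulfide and reduction at C2.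
Stereochemistry: an asymmetric allylation sets a temporary (S)‑C7 carbinol that steers the cycloaddition (C5, C10) and is then oxidised away. C9 comes from conjugate addition anti to C19, C8 and C1 from equilibration to equatorial, C7 from equatorial hydride attack, and C2 from Luche reduction.

Key step: step 11

Conventions: "syn" and "anti" refer to the face of ring A/ring B that carries C19; absolute configurations are those of the SMILES strings.
Assumption: the ligand antipode in step 4 is taken to be the one that delivers the (S)‑carbinol (to be checked by NMR analysis of diastereomeric esters); if the sense is opposite, the enantiomeric ligand is used.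

Step 1
Reactants: 1 methyl 2-methyl-3-oxobutanoate
Product: 2 methyl (Z)-2-methyl-3-(triflyloxy)but-2-enoate
Conditions: Tf2O, 5 M aq. LiOH, toluene, 5 °C
Reagents that add atoms: trifluoromethanesulfonic anhydride, O=S(=O)(OS(=O)(=O)C(F)(F)F)C(F)(F)F
Why: Biphasic enol triflation of a β‑keto ester traps the lithium‑chelated (Z)‑enolate on oxygen, so ester and triflate end up cis, the geometry that later holds C7 and the diene on the same side of C8=C9.

Step 2
Reactants: 2 methyl (Z)-2-methyl-3-(triflyloxy)but-2-enoate
Product: 3 (Z)-4-hydroxy-3-methylbut-2-en-2-yl triflate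
Conditions: DIBAL-H (2.3 equiv), CH2Cl2, −78 °C; Rochelle salt work-up
Reagents that add atoms: none
Why: DIBAL‑H 1,2‑reduction of the unsaturated ester to the allylic alcohol at low temperature should leave the tetrasubstituted enol triflate and its geometry untouched.

Step 3
Reactants: 3 (Z)-4-hydroxy-3-methylbut-2-en-2-yl triflate
Product: 4 (Z)-2-methyl-3-(triflyloxy)but-2-enal
Conditions: activated MnO2, CH2Cl2, rt
Reagents that add atoms: none
Why: MnO2 oxidation of a primary allylic alcohol stops at the aldehyde under neutral conditions that do not isomerise the alkene.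

Step 4
Reactants: 4 (Z)-2-methyl-3-(triflyloxy)but-2-enal; 5 3-chloro-2-(chloromethyl)prop-1-ene
Product: 7 (2Z,4S)-6-(chloromethyl)-4-hydroxy-3-methylhepta-2,6-dien-2-yl triflate, via TMS ether 6 (not isolated)
Conditions: CrCl2 (10 mol %), chiral tridentate 1,8-bis(4-isopropyloxazolin-2-yl)carbazole ligand (12 mol %), Mn powder, TMSCl, DIPEA, 5 (3 equiv), THF, 0 °C to rt; then 1 M HCl, THF, 0 °C
Reagents that add atoms: none
Why: In this catalytic asymmetric Nozaki–Hiyama–Kishi allylation the allylchromium species from the allylic chloride adds to the aldehyde through a closed chair‑like transition state on the ligand‑bearing trivalent chromium, which sets C7 as S, while the absence of nickel keeps the vinyl triflate inert and excess 5 suppresses double allylation.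

Step 5
Reactants: 7 (2Z,4S)-6-(chloromethyl)-4-hydroxy-3-methylhepta-2,6-dien-2-yl triflate
Product: 8 (2Z,4S)-4-(tert-butyldimethylsilyloxy)-6-(chloromethyl)-3-methylhepta-2,6-dien-2-yl triflate
Conditions: TBSCl, imidazole, DMF, rt
Reagents that add atoms: tert-butyldimethylsilyl chloride, CC(C)(C)[Si](C)(C)Cl
Why: Imidazole‑promoted silylation of the secondary allylic alcohol does not touch the stereocentre and gives an ether that survives the metathesis, the Stille coupling and the heating of the key step.

Step 6
Reactants: 8 (2Z,4S)-4-(tert-butyldimethylsilyloxy)-6-(chloromethyl)-3-methylhepta-2,6-dien-2-yl triflate; 9 potassium acrylate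
Product: 10 (4S,5Z)-4-(tert-butyldimethylsilyloxy)-5-methyl-2-methylidene-6-(triflyloxy)hept-5-enyl acrylate
Conditions: Bu4NI (10 mol %), BHT (trace), DMF, 40 °C
Reagents that add atoms: none
Why: SN2 displacement of the primary allylic chloride by the carboxylate (iodide catalysis) brings in C4 and C18; the vinyl triflate does not react with a carboxylate.

Step 7
Reactants: 10 (4S,5Z)-4-(tert-butyldimethylsilyloxy)-5-methyl-2-methylidene-6-(triflyloxy)hept-5-enyl acrylate
Product: 11 4-[(2S,3Z)-2-(tert-butyldimethylsilyloxy)-3-methyl-4-(triflyloxy)pent-3-enyl]furan-2(5H)-one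
Conditions: second-generation Grubbs catalyst RuCl2(=CHPh)(PCy3)(H2IMes) (5 mol %), toluene (5 mM), 80 °C
Reagents that add atoms: none
Why: Ring‑closing metathesis between the acrylate and the 1,1‑disubstituted alkene closes the β‑substituted butenolide (C4=C5) with loss of ethene, and the tetrasubstituted vinyl triflate is too hindered to engage the ruthenium carbene.

Step 8
Reactants: 12 (phenylthio)acetic acid; 13 (E)-1,2-bis(tributylstannyl)ethene
Product: 15 (E)-1-(phenylthio)-4-(tributylstannyl)but-3-en-2-one, via acid chloride 14 (not isolated)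
Conditions: (COCl)2, DMF (cat.), CH2Cl2, 0 °C to rt, evaporate; then 13, AlCl3, CH2Cl2, −78 to −40 °C
Reagents that add atoms: none
Why: Acid chloride formation is followed by aluminium chloride‑promoted ipso‑acylation of the vinylstannane (Friedel–Crafts‑type acyl‑destannylation) with retention of the E geometry; the remaining stannyl group is deactivated by the new carbonyl, and the low temperature should keep the acylium from cyclising onto its own phenyl ring.

Step 9
Reactants: 15 (E)-1-(phenylthio)-4-(tributylstannyl)but-3-en-2-one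
Product: 16 (1Z,3E)-1-(phenylthio)-4-(tributylstannyl)buta-1,3-dien-2-yl acetate
Conditions: KHMDS, THF, −78 °C; then Ac2O, −78 to 0 °C
Reagents that add atoms: acetic anhydride, CC(=O)OC(C)=O
Why: Deprotonation at the only enolisable position (C3) and O‑acylation of the potassium enolate by the hard anhydride should give the enol acetate with oxygen and sulfur cis (chelated enolate), which places the phenylthio group on the outside of the diene.

Step 10
Reactants: 11 4-[(2S,3Z)-2-(tert-butyldimethylsilyloxy)-3-methyl-4-(triflyloxy)pent-3-enyl]furan-2(5H)-one; 16 (1Z,3E)-1-(phenylthio)-4-(tributylstannyl)buta-1,3-dien-2-yl acetate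
Product: 17 4-[(2S,3Z,5E,7Z)-7-acetoxy-2-(tert-butyldimethylsilyloxy)-3,4-dimethyl-8-(phenylthio)octa-3,5,7-trienyl]furan-2(5H)-one
Conditions: Pd(PPh3)4 (10 mol %), CuCl, LiCl, DMSO, 60 °C
Reagents that add atoms: none
Why: Stille coupling under copper‑assisted conditions for congested partners (oxidative addition of zerovalent palladium into the tetrasubstituted vinyl triflate, tin‑to‑copper‑to‑palladium transfer of the dienyl group, reductive elimination) forms C9–C10 with retention of all alkene geometries.

Step 11
Reactants: 17 4-[(2S,3Z,5E,7Z)-7-acetoxy-2-(tert-butyldimethylsilyloxy)-3,4-dimethyl-8-(phenylthio)octa-3,5,7-trienyl]furan-2(5H)-one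
Product: 18 tricyclic adduct (7S; rings A/B trans-fused; C18/C19 γ-lactone on C4/C5; C1=C2 enol acetate; C8=C9 alkene; 3-SPh syn to C19; H4 H10 and 7-OTBS anti to C19)
Conditions: toluene (5 mM, degassed), BHT (10 mol %), 120 °C, sealed tube
Reagents that add atoms: none
Why: The step is a concerted, asynchronous thermal [4+2] cycloaddition in which the electron‑rich 2‑acetoxy‑1‑phenylthio diene (C10=C1–C2=C3, largest coefficient at C10 because of sulfur) adds to the electron‑poor butenolide C4=C5, the C5–C10 bond running ahead of C3–C4. The closest known reaction type is the type 1 intramolecular Diels–Alder reaction of 1,7,9‑decatrienes carrying 2‑acyloxy or 2‑silyloxy dienes and unsaturated lactone dienophiles, which gives trans‑decalins. Ring B closes as the six‑membered cycloadduct ring through both new σ‑bonds, and ring A closes at the same time as a six‑membered carbocycle through the C5–C10 bond across the four‑carbon tether C6–C9 (fused mode), the (Z)‑C8=C9 alkene holding C7 and the diene cis like an ortho‑disubstituted arene. C5 and C10 (trans fusion, C19 anti to H10) follow from the endo placement of the lactone carbonyl under C1–C2 with an (E)‑C10=C1 diene; C4 is cis to C19 because addition to the ring alkene is suprafacial; C3 carries sulfur syn to C19 because sulfur sits on the outside of the diene. The step needs diene‑face selection, which the (S)‑C7 silyloxy group should secure by taking the pseudo‑equatorial site of the half‑chair of the forming ring A and so avoiding a 1,3‑diaxial clash with the incoming C19 methylene. The (E) central alkene rules out 6π‑electrocyclisation, and high dilution with a radical inhibitor suppresses intermolecular and radical pathways.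

Step 12
Reactants: 18 tricyclic adduct (7S-OTBS)
Product: 19 tricyclic (7S)-allylic alcohol (18 without the silyl group)
Conditions: HF·pyridine, pyridine, THF, 0 °C to rt
Reagents that add atoms: none
Why: Buffered HF·pyridine desilylation of the secondary silyl ether leaves the enol acetate, the lactone and the allylic sulfide intact.

Step 13
Reactants: 19 tricyclic (7S)-allylic alcohol
Product: 20 ring A enone (7-oxo-8-ene; C1=C2 enol acetate and 3-SPh unchanged)
Conditions: Dess–Martin periodinane, CH2Cl2, 0 °C to rt
Reagents that add atoms: none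
Why: Dess–Martin oxidation converts the allylic alcohol into the enone without oxidising the aryl sulfide, and the temporary C7 stereocentre is erased here.

Step 14
Reactants: 21 tert-butyl acetate
Product: 22 1-tert-butoxy-1-(tert-butyldimethylsilyloxy)ethene
Conditions: LDA, THF, −78 °C; then TBSCl, DMPU, −78 °C to rt; distillation
Reagents that add atoms: tert-butyldimethylsilyl chloride, CC(C)(C)[Si](C)(C)Cl
Why: Kinetic ester enolate formation and O‑silylation give the distillable silyl ketene acetal that will deliver C11 and C12.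

Step 15
Reactants: 20 ring A enone; 22 1-tert-butoxy-1-(tert-butyldimethylsilyloxy)ethene
Product: 24 7-keto tert-butyl ester (C9 quaternary with C11H2CO2tBu anti and C20 syn to C19; 8-CH3 equatorial), via silyl enol ether 23 (not isolated)
Conditions: Tf2NH (10 mol %), CH2Cl2, −78 to −40 °C; then 1 M HCl, THF, rt
Reagents that add atoms: none
Why: In this Mukaiyama–Michael addition, catalysed by the silyl triflimide formed in situ, the ketene acetal should attack C9 of the silyl‑activated enone from the face anti to the axial C19 methylene, so C11 ends anti and C20 syn to C19; acid hydrolysis of the silyl enol ether then protonates C8 axially and leaves the equatorial methyl, which is also the thermodynamic epimer.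

Step 16
Reactants: 24 7-keto tert-butyl ester
Product: 25 axial (7R)-alcohol (OH syn to C19)
Conditions: NaBH4, THF/MeOH (9:1), −20 °C
Reagents that add atoms: none
Why: Borohydride reduction of a cyclohexanone whose axial face is blocked by the syn‑axial C19 and C20 groups should proceed by equatorial attack and give the axial alcohol; ester, lactone and enol acetate are not reduced at this temperature.

Step 17
Reactants: 25 axial (7R)-alcohol
Product: 26 (7R)-acetate (C1=C2 enol acetate; tert-butyl ester)
Conditions: Ac2O, DMAP, Et3N, CH2Cl2, 40 °C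
Reagents that add atoms: acetic anhydride, CC(=O)OC(C)=O
Why: DMAP‑catalysed acyl transfer with excess anhydride and mild heating is used to overcome the 1,3‑diaxial shielding of the C7 hydroxyl.

Step 18
Reactants: 26 (7R)-acetate; 27 2-bromofuran
Product: 29 2-ketone with equatorial 2-furyl at C1 (furyl anti to C19; 3-SPh and tert-butyl ester in place), via tin enolate 28 (not isolated)
Conditions: Bu3SnOMe, toluene, 60 °C; then 27, PdCl2[P(o-tol)3]2 (5 mol %), toluene, 100 °C; Et3N, CH2Cl2, rt
Reagents that add atoms: none
Why: This is a palladium‑catalysed α‑arylation of a tin enolate (Stille‑type coupling of the enolate made regiospecifically from the enol acetate by acyl transfer to Bu3SnOMe), so arylation can occur only at C1, and the epimerisable C1 centre should settle with the furyl group equatorial because the axial position is syn‑diaxial to C19 and to the C3 sulfide.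

Step 19
Reactants: 29 2-ketone with equatorial 2-furyl at C1
Product: 31 C12 carboxylic acid, via TMS ester 30 (not isolated)
Conditions: TMSOTf, 2,6-lutidine, CH2Cl2, 0 °C; then aq. KH2PO4, THF
Reagents that add atoms: none
Why: Silyl triflate‑mediated cleavage of the tert‑butyl ester (O‑silylation, loss of isobutene, hydrolysis of the silyl ester and of any C2 silyl enol ether on work‑up) runs under lutidine‑buffered, non‑protic conditions that spare the furan and the acetate.

Step 20
Reactants: 31 C12 carboxylic acid
Product: 33 pentacyclic 2,12-diketone (ring C closed; 3-SPh in place), via acid chloride 32 (not isolated)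
Conditions: 1-chloro-N,N,2-trimethylprop-1-en-1-amine, CH2Cl2, 0 °C; then SnCl4, CH2Cl2 (2 mM), −78 to −20 °C
Reagents that add atoms: none
Why: In this intramolecular Friedel–Crafts acylation the acid chloride, made under neutral conditions with the α‑chloroenamine, is ionised by SnCl4 and attacks furan C3, the only ring position the five‑atom chain can reach, closing the seven‑membered ring C.

Step 21
Reactants: 33 pentacyclic 2,12-diketone
Product: 35 2-oxo-3-ene (C3=C4 conjugated with the lactone and the C2 ketone), via sulfoxide 34 (not isolated)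
Conditions: mCPBA (1.0 equiv), CH2Cl2, −78 °C; then DBU, −78 to 0 °C
Reagents that add atoms: none
Why: One equivalent of peracid oxidises the sulfide chemoselectively (it is far more nucleophilic than the acyl‑deactivated furan), and base then induces anti β‑elimination of benzenesulfenate (E1cB through the lactone enolate, the axial C3 sulfinyl group being anti‑periplanar to H4), which installs C3=C4 where a thermal syn‑elimination has no syn hydrogen.

Step 22
Reactants: 35 2-oxo-3-ene
Product: 36 CNP0182929.1
Conditions: NaBH4, CeCl3·7H2O, MeOH/CH2Cl2, −78 °C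
Reagents that add atoms: none
Why: Luche reduction (cerium‑assisted 1,2‑reduction with axial hydride delivery from the face anti to C19) should give the equatorial (2S) allylic alcohol, while the C12 ketone (a hindered vinylogous ester of the furan), the lactone and the acetate remain.

Compound list
1 | methyl 2-methyl-3-oxobutanoate | COC(=O)C(C)C(C)=O | starting material
2 | methyl (Z)-2-methyl-3-(triflyloxy)but-2-enoate | COC(=O)/C(C)=C(/C)OS(=O)(=O)C(F)(F)F | intermediate
3 | (Z)-4-hydroxy-3-methylbut-2-en-2-yl triflate | OC/C(C)=C(/C)OS(=O)(=O)C(F)(F)F | intermediate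
4 | (Z)-2-methyl-3-(triflyloxy)but-2-enal | O=C/C(C)=C(/C)OS(=O)(=O)C(F)(F)F | intermediate
5 | 3-chloro-2-(chloromethyl)prop-1-ene | C=C(CCl)CCl | starting material
6 | TMS ether of 7 (formed in the flask) | ClCC(=C)C[C@H](O[Si](C)(C)C)/C(C)=C(C)\OS(=O)(=O)C(F)(F)F | intermediate
7 | (2Z,4S)-6-(chloromethyl)-4-hydroxy-3-methylhepta-2,6-dien-2-yl triflate | ClCC(=C)C[C@H](O)/C(C)=C(C)\OS(=O)(=O)C(F)(F)F | intermediate
8 | (2Z,4S)-4-(tert-butyldimethylsilyloxy)-6-(chloromethyl)-3-methylhepta-2,6-dien-2-yl triflate | ClCC(=C)C[C@H](O[Si](C)(C)C(C)(C)C)/C(C)=C(C)\OS(=O)(=O)C(F)(F)F | intermediate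
9 | potassium acrylate | [K+].[O-]C(=O)C=C | starting material
10 | (4S,5Z)-4-(tert-butyldimethylsilyloxy)-5-methyl-2-methylidene-6-(triflyloxy)hept-5-enyl acrylate | C=CC(=O)OCC(=C)C[C@H](O[Si](C)(C)C(C)(C)C)/C(C)=C(C)\OS(=O)(=O)C(F)(F)F | intermediate
11 | 4-[(2S,3Z)-2-(tert-butyldimethylsilyloxy)-3-methyl-4-(triflyloxy)pent-3-enyl]furan-2(5H)-one | O=C1OCC(C[C@H](O[Si](C)(C)C(C)(C)C)/C(C)=C(C)\OS(=O)(=O)C(F)(F)F)=C1 | intermediate
12 | (phenylthio)acetic acid | OC(=O)CSc1ccccc1 | starting material
13 | (E)-1,2-bis(tributylstannyl)ethene | CCCC[Sn](CCCC)(CCCC)/C=C/[Sn](CCCC)(CCCC)CCCC | starting material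
14 | (phenylthio)acetyl chloride (formed in the flask) | ClC(=O)CSc1ccccc1 | intermediate
15 | (E)-1-(phenylthio)-4-(tributylstannyl)but-3-en-2-one | CCCC[Sn](CCCC)(CCCC)/C=C/C(=O)CSc1ccccc1 | intermediate
16 | (1Z,3E)-1-(phenylthio)-4-(tributylstannyl)buta-1,3-dien-2-yl acetate | CCCC[Sn](CCCC)(CCCC)/C=C/C(OC(C)=O)=C/Sc1ccccc1 | intermediate
17 | 4-[(2S,3Z,5E,7Z)-7-acetoxy-2-(tert-butyldimethylsilyloxy)-3,4-dimethyl-8-(phenylthio)octa-3,5,7-trienyl]furan-2(5H)-one | O=C1OCC(C[C@H](O[Si](C)(C)C(C)(C)C)/C(C)=C(C)\C=C\C(OC(C)=O)=C\Sc2ccccc2)=C1 | intermediate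
18 | tricyclic Diels–Alder adduct (7S-OTBS anti to C19; trans-fused rings A/B; γ-lactone; C1=C2 enol acetate; C8=C9; 3-SPh syn to C19) | C[Si](C)(C(C)(C)C)O[C@H]1C[C@]23COC(=O)[C@@H]3[C@H](Sc4ccccc4)C(OC(C)=O)=C[C@@H]2C(C)=C1C | intermediate
19 | tricyclic (7S)-allylic alcohol | O[C@H]1C[C@]23COC(=O)[C@@H]3[C@H](Sc4ccccc4)C(OC(C)=O)=C[C@@H]2C(C)=C1C | intermediate
20 | ring A enone (7-oxo-8-ene) | O=C1C[C@]23COC(=O)[C@@H]3[C@H](Sc4ccccc4)C(OC(C)=O)=C[C@@H]2C(C)=C1C | intermediate
21 | tert-butyl acetate | CC(=O)OC(C)(C)C | starting material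
22 | 1-tert-butoxy-1-(tert-butyldimethylsilyloxy)ethene | C=C(OC(C)(C)C)O[Si](C)(C)C(C)(C)C | intermediate
23 | C7 silyl enol ether of 24 (formed in the flask) | CC(C)(C)[Si](C)(C)OC=1C[C@]23COC(=O)[C@@H]3[C@H](Sc4ccccc4)C(OC(C)=O)=C[C@@H]2[C@@](C)(CC(=O)OC(C)(C)C)C=1C | intermediate
24 | 7-keto tert-butyl ester (C9 quaternary; C11 anti and C20 syn to C19; 8-CH3 equatorial) | O=C1C[C@]23COC(=O)[C@@H]3[C@H](Sc4ccccc4)C(OC(C)=O)=C[C@@H]2[C@@](C)(CC(=O)OC(C)(C)C)[C@@H]1C | intermediate
25 | axial (7R)-alcohol | O[C@@H]1C[C@]23COC(=O)[C@@H]3[C@H](Sc4ccccc4)C(OC(C)=O)=C[C@@H]2[C@@](C)(CC(=O)OC(C)(C)C)[C@@H]1C | intermediate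
26 | (7R)-acetate with C1=C2 enol acetate | CC(=O)O[C@@H]1C[C@]23COC(=O)[C@@H]3[C@H](Sc4ccccc4)C(OC(C)=O)=C[C@@H]2[C@@](C)(CC(=O)OC(C)(C)C)[C@@H]1C | intermediate
27 | 2-bromofuran | Brc1ccco1 | starting material
28 | C2 O-tributylstannyl enolate of 26 (formed in the flask) | CC(=O)O[C@@H]1C[C@]23COC(=O)[C@@H]3[C@H](Sc4ccccc4)C(O[Sn](CCCC)(CCCC)CCCC)=C[C@@H]2[C@@](C)(CC(=O)OC(C)(C)C)[C@@H]1C | intermediate
29 | 2-ketone with equatorial 2-furyl at C1 | CC(=O)O[C@@H]1C[C@]23COC(=O)[C@@H]3[C@H](Sc4ccccc4)C(=O)[C@@H](c4ccco4)[C@@H]2[C@@](C)(CC(=O)OC(C)(C)C)[C@@H]1C | intermediate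
30 | trimethylsilyl ester of 31 (formed in the flask) | CC(=O)O[C@@H]1C[C@]23COC(=O)[C@@H]3[C@H](Sc4ccccc4)C(=O)[C@@H](c4ccco4)[C@@H]2[C@@](C)(CC(=O)O[Si](C)(C)C)[C@@H]1C | intermediate
31 | C12 carboxylic acid | CC(=O)O[C@@H]1C[C@]23COC(=O)[C@@H]3[C@H](Sc4ccccc4)C(=O)[C@@H](c4ccco4)[C@@H]2[C@@](C)(CC(=O)O)[C@@H]1C | intermediate
32 | C12 acid chloride (formed in the flask) | CC(=O)O[C@@H]1C[C@]23COC(=O)[C@@H]3[C@H](Sc4ccccc4)C(=O)[C@@H](c4ccco4)[C@@H]2[C@@](C)(CC(=O)Cl)[C@@H]1C | intermediate
33 | pentacyclic 2,12-diketone with 3-SPh (ring C closed) | CC(=O)O[C@@H]1C[C@@]23COC(=O)[C@@H]2[C@H](Sc5ccccc5)C(=O)[C@H]2c4occc4C(=O)C[C@@](C)([C@@H]1C)[C@@H]23 | intermediate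
34 | C3 sulfoxide of 33 (sulfur epimers; formed in the flask) | CC(=O)O[C@@H]1C[C@@]23COC(=O)[C@@H]2[C@H](S(=O)c5ccccc5)C(=O)[C@H]2c4occc4C(=O)C[C@@](C)([C@@H]1C)[C@@H]23 | intermediate
35 | 2-oxo-3-ene | CC(=O)O[C@@H]1C[C@@]23COC(=O)C2=CC(=O)[C@H]2c4occc4C(=O)C[C@@](C)([C@@H]1C)[C@@H]23 | intermediate
36 | CNP0182929.1: (1S,2S,5S,7R,8S,9R,10R)-7-acetoxy-2-hydroxy-12-oxo-3-en-18,19-olide with the furan bridging C1 and C12 (clerodane numbering; 7-OAc axial; 2-OH equatorial) | CC(=O)O[C@@H]1C[C@@]23COC(=O)C2=C[C@H](O)[C@H]2c4occc4C(=O)C[C@@](C)([C@@H]1C)[C@@H]23 | target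

Total step count: 22. Longest linear sequence: 19 steps (steps 1–7, 10–13 and 15–22, from 1).

Steps most likely to fail

Step 18 (furylation at C1). Transmetalation and reductive elimination at the congested C1 may be slow, so that β‑hydride loss toward C10 or isomerisation of the tin enolate toward C3 takes over. The fallback reverses the polarity; it sets out from 26 and returns at 29. The tin enolate 28, made as in step 18, would be quenched at −78 °C with N‑bromosuccinimide to give the 1‑bromo‑2‑ketone F1 (the enolate should react far faster than the sulfide). F1 would then be coupled with 2‑furylzinc chloride F2 (from 27 by bromine–lithium exchange with n‑BuLi, then ZnCl2) under NiCl2·glyme/bis(oxazolinyl)pyridine catalysis, a Negishi coupling of a secondary α‑bromo ketone that passes through the C1 radical and is less sensitive to crowding. The same base equilibration then leads to 29.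

Step 15 (quaternary C9). The tetrasubstituted β‑carbon may not accept the nucleophile (or 1,2‑addition may compete), or the facial selectivity may be poor. The fallback transfers the two‑carbon unit intramolecularly from the C7 oxygen; it sets out from 19 and returns at 24. Bromoacetyl bromide and pyridine would give the C7 bromoacetate F3. Zinc dust in THF at 65 °C would trigger the Reformatsky–Claisen rearrangement, which delivers C11 suprafacially to the face of the C7–O bond (anti to C19) and gives the 7‑ene acid F4. tert‑Butyl 2,2,2‑trichloroacetimidate would convert F4 into the tert‑butyl ester F5. Hydroboration (BH3·SMe2, 0 °C, expected to prefer the trialkyl alkene over the deactivated enol acetate; trimethylamine N‑oxide for the oxidation, which leaves the sulfide alone) from the face anti to C19 and C20 would give the equatorial C7 alcohol F6 with H8 already anti. Dess–Martin oxidation of F6 gives 24.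

Step 11 (key cycloaddition). At the temperature the trisubstituted dienophile needs, a [1,5]‑hydrogen shift of H7 into the cis‑dienyl system or erosion of the facial control may compete. The fallback uses a more electron‑rich diene so that the cyclisation runs cooler; it sets out from 15 and returns at 18. TBSOTf and Et3N would convert 15 into the 2‑silyloxy diene F7, which would be coupled with 11 as in step 10 to the silyloxy tetraene F8. F8 should cyclise well below 120 °C to the silyl enol ether adduct F9. Fluoride‑triggered O‑acetylation (anhydrous benzyltrimethylammonium fluoride, Ac2O, THF, −78 °C; the enol silyl ether is cleaved much faster than the secondary silyl ether) would convert F9 regiospecifically into 18.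

Further compounds
F1 | step 18 | 1-bromo-2-ketone from 26 (C1 epimers) | CC(=O)O[C@@H]1C[C@]23COC(=O)[C@@H]3[C@H](Sc4ccccc4)C(=O)C(Br)[C@@H]2[C@@](C)(CC(=O)OC(C)(C)C)[C@@H]1C
F2 | step 18 | 2-furylzinc chloride | Cl[Zn]c1ccco1
F3 | step 15 | C7 bromoacetate of 19 | BrCC(=O)O[C@H]1C[C@]23COC(=O)[C@@H]3[C@H](Sc4ccccc4)C(OC(C)=O)=C[C@@H]2C(C)=C1C
F4 | step 15 | 7-ene C12 acid with quaternary C9 | C=1C[C@]23COC(=O)[C@@H]3[C@H](Sc4ccccc4)C(OC(C)=O)=C[C@@H]2[C@@](C)(CC(=O)O)C=1C
F5 | step 15 | tert-butyl ester of F4 | C=1C[C@]23COC(=O)[C@@H]3[C@H](Sc4ccccc4)C(OC(C)=O)=C[C@@H]2[C@@](C)(CC(=O)OC(C)(C)C)C=1C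
F6 | step 15 | equatorial C7 alcohol (7-epimer of 25) | O[C@H]1C[C@]23COC(=O)[C@@H]3[C@H](Sc4ccccc4)C(OC(C)=O)=C[C@@H]2[C@@](C)(CC(=O)OC(C)(C)C)[C@@H]1C
F7 | step 11 | (1Z,3E)-2-(tert-butyldimethylsilyloxy)-1-(phenylthio)-4-(tributylstannyl)buta-1,3-diene | CCCC[Sn](CCCC)(CCCC)/C=C/C(O[Si](C)(C)C(C)(C)C)=C/Sc1ccccc1
F8 | step 11 | silyloxy tetraene (17 with OTBS in place of OAc) | O=C1OCC(C[C@H](O[Si](C)(C)C(C)(C)C)/C(C)=C(C)\C=C\C(O[Si](C)(C)C(C)(C)C)=C\Sc2ccccc2)=C1
F9 | step 11 | silyl enol ether adduct (18 with OTBS in place of OAc at C2) | C[Si](C)(C(C)(C)C)O[C@H]1C[C@]23COC(=O)[C@@H]3[C@H](Sc4ccccc4)C(O[Si](C)(C)C(C)(C)C)=C[C@@H]2C(C)=C1C
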